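At 8.00 h the north-east run held 13.6 % of product against 10.4 % in the south run, which is more product but less for each equivalent of coupling partner.

| setting | south | north-east | flask |
|---|---|---|---|
| solid substrate | 0.050 M | 0.050 M | 0.050 M |
| coupling partner | 0.60 equiv | 0.90 equiv | 1.20 equiv |
| remark | run made earlier | run made earlier |  |
| time |  |  | 30 h |

| run | time / h | product / % | solid substrate / % |
|---|---|---|---|
| south | 2.00 | 4.0 | 66.6 |
| south | 4.00 | 8.9 | 57.3 |
| south | 8.00 | 10.4 | 54.2 |
| south | 15.0 | 9.4 | 53.6 |
| south | 30.0 | 9.2 | 54.1 |
| north-east | 2.00 | 5.2 | 64.4 |
| north-east | 4.00 | 12.5 | 54.5 |
| north-east | 8.00 | 13.6 | 49.6 |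
| north-east | 15.0 | 13.1 | 50.1 |
| north-east | 30.0 | 12.8 | 51.3 |

(readings scatter by 0.5 percentage points)

- time, not beyond 30 h, at which the flask holds most product
- the amount of product, in percent of the solid substrate charged, at that time
- earliest time at which at least nineteen twentieths of that best amount are there
- latest time at which they still are

- solid substrate is a solid; its amount is given per volume of the solution
- at the start none of the solid substrate is in solution
- a reading or a percentage of product counts all its forms, free or not

I built the flask up one process at a time. With the main step alone, solid substrate and coupling partner going one for one to product, the south run could have reached a product figure equal to its 0.60 equiv, and its readings stopped far below that.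

Next I added dissolving. At 30.0 h the part of each charge that was neither solid nor product was

36.7 % (south), 35.9 % (north-east).

I took this as a dissolved pool, and with 54.1 % still solid in the south run, I did not look to the solid for the stop.

Last I added a loss of coupling partner by a route of its own. Both runs had their highest reading at 8.00 h despite different charges, so I made the coupling partner the limiting reagent and carried one quantity, the capture share: the best product per equivalent of coupling partner charged.

south: 0.173

north-east: 0.151

flask, north-east share held: 18.1 %

flask, the fall continued: 15.5 %

I committed to the first figure, from the nearer run, with the second as my low margin. For the times I expected a peak near 8.00 h. The north-east run stood at 91.9 % of its peak reading at 4.00 h, so I put the opening just after that, and the closing near 15.0 h.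

The forecast gave 17.3 % at 7 h, with the window from 4.3 h to 22 h, and read the runs thus: “This suggests equilibrium or a stall, not exhaustion of the partner.”

The flask peaked at 8.87 h with 17.8 %, and the window asked for ran from 5.54 h to 17.3 h.

    starting material + coupling partner ⇌ intermediate (K = 19.0 /M, k = 0.00584 /M/s)
    intermediate ⇌ product + by-product (K = 0.470 M, k = 3.67 × 10⁻⁴ /s)
    coupling partner + product ⇌ idle adduct, settled at all times (K = 35.1 /M)
    solid substrate ⇌ starting material, rate k4*(cs4 - [starting material]) while solid is left; crystals form when [starting material] > cs4 (solubility = 18.0 mM, k = 2.55 × 10⁻⁴ /s)
    coupling partner → decomposed reagent (k = 1.51 × 10⁻⁴ /s)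

At that peak the coupling partner stood at 0.683 % of its charge. The flask's capture share came to 0.148. Applied to a neighbour charged with 4.80 equiv, the north-east share gives 72.5 %. That neighbour's best was 49.5 %, a capture share of 0.103, lower than the north-east share.

The readings are calculated with made-up constants, noise included.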